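Set the two earlier runs side by side: the north-west flask, charged heavier, still holds 12.1% of its solid at 20.0 min, more than the 1.0% left in the south-east flask at 8.00 min.

| setting | south-east | north-west | flask |
|---|---|---|---|
| solid substrate | 30 mM | 45 mM | 30 mM |
| catalyst | 0.15 mM | 0.15 mM | 0.15 mM |
| remark | the very flask that is asked about, followed so far | run made earlier |  |
| time |  |  | 20 min |

- south-east (time / min: target / %, solid substrate / %): 0.667: 0.7, 72.2; 2.00: 2.0, 41.2; 4.00: 2.6, 22.3; 6.00: 3.8, 8.9; 8.00: 6.2, 1.0
- north-west (time / min: target / %, solid substrate / %): 1.50: 0, 67.8; 3.00: 1.3, 53.3; 6.00: 1.9, 38.9; 10.0: 3.9, 30.0; 20.0: 9.4, 12.1

(readings scatter by 1 percentage point)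

- solid substrate is a solid; its amount is given per volume of the solution
- the earlier runs were read with a standard deviation of 1 percentage point
- candidate steps: starting material <-> other conformer; catalyst + other conformer -> catalyst + isomer of the product; starting material + catalyst -> catalyst + target; solid substrate <-> starting material
- at the start none of the solid substrate is in solution

- beta: doubling the solubility of the solid substrate, all else as stated
- alpha: doubling the dissolution coefficient of the solid substrate, all else as stated
- eta: doubling the amount of catalyst, all else as stated

- target at 20 min, in percent of the solid substrate charged
- the change that raises the amount of target at 20 min, in percent of the solid substrate charged most ("none" if none brings more than 2 percentage points) (beta / alpha / eta / none)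
- amount of target at 20 min, in percent of the solid substrate charged, after beta

While solid stands, dissolving refills the solution, so freeze c(starting material) at one level. Between 10.0 min and 20.0 min the north-west target climbs at 0.247 mM min⁻¹, and by 6.00 min about 27.5 mM has left its solid. Take that as the level. Dividing gives a pseudo-first-order constant of 0.00900 min⁻¹, and from it the target half-life, the time in which the step to target by itself halves c(starting material) at this catalyst charge: 77.0 min.

Now build two extreme versions of the south-east flask, the one asked about. In the first, the level stands from time zero, and target reaches 16.5% at 20 min. In the second, nothing reacts until 8.00 min, and then the level stands, giving 9.90%. The real south-east flask lies between them: it starts with an empty solution, yet it already shows 6.2% target at 8.00 min. Take the middle as your own reckoning, 13.2%.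

The forecast says 13%, within 11% to 15.5%, and 14.3% after beta. It names eta as best, holding that “Doubling solubility or the dissolution coefficient” earns about 1 point.

The flask gives 12.3%, and 13.2% after beta. The change eta gains 10 percentage points, more than beta's 0.9 points or alpha's 0.5 points.

    starting material ⇌ other conformer (K = 0.590, k = 0.0550 min⁻¹)
    catalyst + other conformer → catalyst + isomer of the product (k = 150 L mol⁻¹ min⁻¹)
    starting material + catalyst → catalyst + target (k = 67.0 L mol⁻¹ min⁻¹)
    solid substrate ⇌ starting material, rate k4*(cs4 - [starting material]) while solid is left; crystals form when [starting material] > cs4 (solubility = 24.0 mM, k = 0.610 min⁻¹)

In the scheme the target step runs in proportion to catalyst, so at 0.60 mM the estimated target half-life of 77.0 min scales to 19.3 min and the scheme's 69 min to 17.2 min, and that neighbour flask stands at 38.9% target at 20.0 min. The asked flask has not come to rest at 20 min: it has run 0.290 of the scheme's target half-life and still holds 53.6% starting material and 26.0% other conformer. Ten times the time spans 2.90 of these half-lives; by then starting material is down to 3.85% and other conformer to 2.09%, while target has risen to 45.8% and isomer of the product from 8.07% to 48.3%.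

(The numbers in the tables were computed with constants of no real substance; scatter was added.)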